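**Retrosynthetic overview**
1. Target 14 ⇐ tetra-MOM flavone 13 by methanolysis of four MOM ethers.
2. 13 ⇐ salicylaldehyde 12 + aryl alkyne 7 (key step): the formyl carbon of 12, normally an electrophile, reacts as an acyl-rhodium (acyl anion equivalent) and is joined to the alkyl-bearing alkyne carbon (C4–C3), then O1–C2 closes.
3. 7 ⇐ lithium acetylide of 5 + (2R,3R)-epoxygeraniol 2, through the Payne-rearranged terminal epoxide 6; both stereocentres come from one Sharpless epoxidation of geraniol.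
4. 12 ⇐ 2,4,6-trihydroxybenzaldehyde (bis-MOM, O-prenyl, para-Claisen–Cope fixes the 6-prenyl position); 5 ⇐ 2,4-dihydroxybenzaldehyde (MOM, Ohira–Bestmann).
5. Ring order: the A and B benzene rings are bought; the pyran-4-one ring is the only ring built, in step 8.

Assumption: the SMILES is read as the (2S,3R)-diol in the side chain (secondary carbinol S, tertiary carbinol R); D-(−)-diethyl tartrate and 2,4,6-trihydroxybenzaldehyde are taken as ordinary catalogue items.

**Step 1**
Reactants: 1 geraniol [(2E)-3,7-dimethylocta-2,6-dien-1-ol]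
Product: 2 [(2R,3R)-3-methyl-3-(4-methylpent-3-en-1-yl)oxiran-2-yl]methanol ((2R,3R)-2,3-epoxygeraniol)
Conditions: Ti(OiPr)4 (5 mol %), D-(−)-diethyl tartrate (7.5 mol %), t-BuOOH (1.5 equiv, in decane), 4 Å MS, CH2Cl2, −20 °C
Reagents that add atoms: tert-butyl hydroperoxide, CC(C)(C)OO
Why: Katsuki–Sharpless asymmetric epoxidation is selective for the allylic 2,3-alkene over the remote 6,7-alkene, and D-(−)-tartrate delivers oxygen to the face that gives the (2R,3R)-epoxide, the source of both stereocentres of the target (typically ≥ 90 % ee).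

**Step 2**
Reactants: 3 2,4-dihydroxybenzaldehyde
Product: 4 2,4-bis(methoxymethoxy)benzaldehyde
Conditions: MOMCl (3 equiv), K2CO3, acetone, reflux
Reagents that add atoms: chloromethyl methyl ether, COCCl
Why: Williamson-type O-alkylation with MOMCl caps both phenols, the excess reagent and reflux also forcing the hydrogen-bonded ortho-OH to react.

**Step 3**
Reactants: 4 2,4-bis(methoxymethoxy)benzaldehyde
Product: 5 1-ethynyl-2,4-bis(methoxymethoxy)benzene
Conditions: dimethyl (1-diazo-2-oxopropyl)phosphonate, K2CO3, MeOH, 0 °C → rt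
Reagents that add atoms: dimethyl (1-diazo-2-oxopropyl)phosphonate, CC(=O)C(=[N+]=[N-])P(=O)(OC)OC
Why: Seyferth–Gilbert homologation with the Ohira–Bestmann reagent turns the aryl aldehyde into the terminal alkyne under mild basic conditions that MOM ethers tolerate.

**Step 4**
Reactants: 2 (2R,3R)-2,3-epoxygeraniol; 5 1-ethynyl-2,4-bis(methoxymethoxy)benzene
Product: 7 (4S,5R)-1-[2,4-bis(methoxymethoxy)phenyl]-5,9-dimethyldec-8-en-1-yne-4,5-diol, via Payne-rearranged terminal epoxide 6 (not isolated)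
Conditions: 5 (2.5 equiv), n-BuLi (2.4 equiv), THF, −78 → 0 °C; then 2, DMSO, 0 → 45 °C; then H2O
Reagents that add atoms: none
Why: Proposed new method: in-flask anionic Payne rearrangement with acetylide capture, in which the C1 alkoxide of 2 opens the epoxide at C2 with inversion (2R → 2S, C3 untouched) to give a small equilibrium share of terminal epoxide 6, whose CH2 is the only SN2-accessible carbon in the mixture and is attacked by the lithium arylacetylide (Curtin–Hammett), fixing the (4S,5R)-diol; the closest known chemistry is Payne rearrangement–opening of 2,3-epoxy alcohols by thiolates or sulfur ylides and acetylide opening of terminal epoxides in DMSO.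

**Step 5**
Reactants: 8 2,4,6-trihydroxybenzaldehyde
Product: 9 2-hydroxy-4,6-bis(methoxymethoxy)benzaldehyde
Conditions: MOMCl (2.2 equiv), iPr2NEt (2.5 equiv), CH2Cl2, 0 °C → rt
Reagents that add atoms: chloromethyl methyl ether, COCCl
Why: Selective O-alkylation protects the 4-OH and one ortho-OH, while the last ortho-OH is deactivated by its hydrogen bond to the aldehyde and stays free.

**Step 6**
Reactants: 9 2-hydroxy-4,6-bis(methoxymethoxy)benzaldehyde
Product: 10 2,4-bis(methoxymethoxy)-6-[(3-methylbut-2-en-1-yl)oxy]benzaldehyde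
Conditions: prenyl bromide (1.3 equiv), K2CO3, DMF, rt
Reagents that add atoms: prenyl bromide (1-bromo-3-methylbut-2-ene), CC(C)=CCBr
Why: Williamson etherification of the chelated phenol with the allylic bromide in a polar aprotic solvent gives the O-prenyl ether needed for the rearrangement.

**Step 7**
Reactants: 10 2,4-bis(methoxymethoxy)-6-[(3-methylbut-2-en-1-yl)oxy]benzaldehyde
Product: 12 2-hydroxy-4,6-bis(methoxymethoxy)-5-(3-methylbut-2-en-1-yl)benzaldehyde, via ortho-Claisen dienone 11 (not isolated)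
Conditions: PhNEt2, 200 °C, sealed tube, Ar, 3 h
Reagents that add atoms: none
Why: Aromatic Claisen rearrangement ([3,3]) to the ortho dienone, then Cope rearrangement ([3,3]) to the para position and tautomerisation (para-Claisen–Cope), puts a normal prenyl group para to the freed phenol, between the two MOM ethers, as in the analogous acetophenone series.

**Step 8 (key step)**
Reactants: 12 2-hydroxy-4,6-bis(methoxymethoxy)-5-(3-methylbut-2-en-1-yl)benzaldehyde; 7 (4S,5R)-1-[2,4-bis(methoxymethoxy)phenyl]-5,9-dimethyldec-8-en-1-yne-4,5-diol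
Product: 13 2-[2,4-bis(methoxymethoxy)phenyl]-3-[(2S,3R)-2,3-dihydroxy-3,7-dimethyloct-6-en-1-yl]-5,7-bis(methoxymethoxy)-6-(3-methylbut-2-en-1-yl)-4H-chromen-4-one
Conditions: 12 (1.2 equiv), [RhCl(cod)]2 (2.5 mol %), C5H2Ph4 (10 mol %), Cu(OAc)2·H2O (2.2 equiv), o-xylene, 125 °C, N2
Reagents that add atoms: none
Why: Rh-catalysed oxidative annulation of a salicylaldehyde with an internal alkyne, in which phenol-directed formyl C–H metalation makes the aldehyde carbon an acyl-rhodium nucleophile (an acyl anion equivalent, reversed polarity) that adds to the alkyl-bearing alkyne carbon (C4–C3) while the aryl-bearing carbon stays on rhodium and then closes O1–C2 by reductive elimination, Cu(OAc)2 re-oxidising Rh(I) and the remote diol stereocentres staying untouched.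

**Step 9**
Reactants: 13 tetra-MOM flavone diol
Product: 14 2-(2,4-dihydroxyphenyl)-3-[(2S,3R)-2,3-dihydroxy-3,7-dimethyloct-6-en-1-yl]-5,7-dihydroxy-6-(3-methylbut-2-en-1-yl)-4H-chromen-4-one (target)
Conditions: HCl (1.25 M in MeOH), 40 °C, 2 h
Reagents that add atoms: none
Why: Acid-catalysed acetal exchange (methanolysis) removes all four MOM groups at a temperature low enough to spare the prenyl/phenol pairs, the tertiary alcohol and the trisubstituted alkene, and no stereocentre is touched.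

**Compound list**
1 | geraniol, (2E)-3,7-dimethylocta-2,6-dien-1-ol | CC(C)=CCC/C(C)=C/CO | starting material
2 | [(2R,3R)-3-methyl-3-(4-methylpent-3-en-1-yl)oxiran-2-yl]methanol | OC[C@H]1O[C@]1(C)CCC=C(C)C | intermediate
3 | 2,4-dihydroxybenzaldehyde | O=Cc1ccc(O)cc1O | starting material
4 | 2,4-bis(methoxymethoxy)benzaldehyde | O=Cc1ccc(OCOC)cc1OCOC | intermediate
5 | 1-ethynyl-2,4-bis(methoxymethoxy)benzene | C#Cc1ccc(OCOC)cc1OCOC | intermediate
6 | (2R)-6-methyl-2-[(2S)-oxiran-2-yl]hept-5-en-2-ol (Payne-rearranged epoxide, present as its alkoxide, not isolated) | CC(C)=CCC[C@@](C)(O)[C@@H]1CO1 | intermediate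
7 | (4S,5R)-1-[2,4-bis(methoxymethoxy)phenyl]-5,9-dimethyldec-8-en-1-yne-4,5-diol | CC(C)=CCC[C@@](C)(O)[C@@H](O)CC#Cc1ccc(OCOC)cc1OCOC | intermediate
8 | 2,4,6-trihydroxybenzaldehyde | O=Cc1c(O)cc(O)cc1O | starting material
9 | 2-hydroxy-4,6-bis(methoxymethoxy)benzaldehyde | O=Cc1c(O)cc(OCOC)cc1OCOC | intermediate
10 | 2,4-bis(methoxymethoxy)-6-[(3-methylbut-2-en-1-yl)oxy]benzaldehyde | O=Cc1c(OCC=C(C)C)cc(OCOC)cc1OCOC | intermediate
11 | 2,4-bis(methoxymethoxy)-5-(2-methylbut-3-en-2-yl)-6-oxocyclohexa-1,3-diene-1-carbaldehyde (racemic ortho-Claisen dienone, not isolated) | O=CC1=C(OCOC)C=C(OCOC)C(C(C)(C)C=C)C1=O | intermediate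
12 | 2-hydroxy-4,6-bis(methoxymethoxy)-5-(3-methylbut-2-en-1-yl)benzaldehyde | O=Cc1c(O)cc(OCOC)c(CC=C(C)C)c1OCOC | intermediate
13 | 2-[2,4-bis(methoxymethoxy)phenyl]-3-[(2S,3R)-2,3-dihydroxy-3,7-dimethyloct-6-en-1-yl]-5,7-bis(methoxymethoxy)-6-(3-methylbut-2-en-1-yl)-4H-chromen-4-one | CC(C)=CCC[C@@](C)(O)[C@@H](O)Cc1c(-c2ccc(OCOC)cc2OCOC)oc2cc(OCOC)c(CC=C(C)C)c(OCOC)c2c1=O | intermediate
14 | 2-(2,4-dihydroxyphenyl)-3-[(2S,3R)-2,3-dihydroxy-3,7-dimethyloct-6-en-1-yl]-5,7-dihydroxy-6-(3-methylbut-2-en-1-yl)-4H-chromen-4-one | CC(C)=CCC[C@@](C)(O)[C@@H](O)Cc1c(-c2ccc(O)cc2O)oc2cc(O)c(CC=C(C)C)c(O)c2c1=O | target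

**Count and risks**
Total steps: 9. Longest linear sequence: 5 steps (8 → 9 → 10 → 12 → 13 → 14; the branch 3 → 4 → 5 → 7 → 13 → 14 is equally long).

Most likely to fail, step 8 (annulation): the aldehyde is hindered and electron-rich, decarbonylation to a benzofuran can compete, and the free homopropargylic diol could disturb the alkyne insertion regiochemistry. The fallback is a normal-polarity diketone route that sets out from 7 and 12 and comes back at 14. Compound 7 is protected with 2,2-dimethoxypropane/PPTS as the alkyne acetonide F7. Gold(I)-catalysed hydration (IPrAuNTf2, dioxane–H2O, 60 °C) gives the aryl ketone F8. Compound 12 is silylated (TBSCl, imidazole) to the TBS ether F9. The lithium enolate of F8 (LDA, THF, −78 °C) adds to F9 to give the aldol F10, a diastereomer mixture that does not matter. Dess–Martin oxidation gives the 1,3-diketone F11. TBAF then AcOH at 60 °C frees only the phenol para to the prenyl group and cyclodehydrates to the flavone acetonide F12. Methanolic HCl converts F12 into 14.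

Second, step 4 (Payne/acetylide cascade): the Payne equilibrium lies on the side of 2, and the acetylide may act as a base instead. The fallback separates the two events; it sets out from 2 and comes back at 7. Compound 2 is opened under aqueous Payne conditions (PhSH, NaOH, t-BuOH–H2O, 70 °C) to the thioether diol F1. S-Methylation (Me3OBF4, CH2Cl2) and brief treatment with aqueous NaOH at 0 °C close the sulfonium to epoxide 6, now isolated. N-(Trimethylsilyl)imidazole caps its tertiary alcohol as the silylated epoxide F2, so no alkoxide can rearrange back. The lithium acetylide of 5 with BF3·OEt2 (THF, −78 °C) opens F2 at the CH2 to the silyl ether alcohol F3, and TBAF gives 7.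

Third, step 7 (para-Claisen–Cope): the ortho dienone may simply tautomerise to the reverse-prenyl phenol, and the aldehyde may suffer at 200 °C. The fallback uses directed metalation instead of a sigmatropic shift; it sets out from 9 and comes back at 12. Compound 9 is silylated (TIPSOTf, 2,6-lutidine) to the TIPS ether F4. The aldehyde is masked with HC(OMe)3/PPTS/MeOH as the dimethyl acetal F5. n-BuLi (THF, 0 °C) lithiates the position flanked by the two MOM ethers, and prenyl bromide gives the prenylated acetal F6. PPTS in wet acetone followed by TBAF returns 12.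

**Further compounds**
F1 | step 4 | (2R,3R)-3,7-dimethyl-1-(phenylsulfanyl)oct-6-ene-2,3-diol | CC(C)=CCC[C@@](C)(O)[C@@H](O)CSc1ccccc1
F2 | step 4 | trimethyl{[(2R)-6-methyl-2-[(2S)-oxiran-2-yl]hept-5-en-2-yl]oxy}silane | CC(C)=CCC[C@@](C)(O[Si](C)(C)C)[C@@H]1CO1
F3 | step 4 | (4S,5R)-1-[2,4-bis(methoxymethoxy)phenyl]-5,9-dimethyl-5-[(trimethylsilyl)oxy]dec-8-en-1-yn-4-ol | CC(C)=CCC[C@@](C)(O[Si](C)(C)C)[C@@H](O)CC#Cc1ccc(OCOC)cc1OCOC
F4 | step 7 | 2,4-bis(methoxymethoxy)-6-{[tri(propan-2-yl)silyl]oxy}benzaldehyde | O=Cc1c(O[Si](C(C)C)(C(C)C)C(C)C)cc(OCOC)cc1OCOC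
F5 | step 7 | [2-(dimethoxymethyl)-3,5-bis(methoxymethoxy)phenoxy]tri(propan-2-yl)silane | COC(OC)c1c(O[Si](C(C)C)(C(C)C)C(C)C)cc(OCOC)cc1OCOC
F6 | step 7 | [2-(dimethoxymethyl)-3,5-bis(methoxymethoxy)-4-(3-methylbut-2-en-1-yl)phenoxy]tri(propan-2-yl)silane | COC(OC)c1c(O[Si](C(C)C)(C(C)C)C(C)C)cc(OCOC)c(CC=C(C)C)c1OCOC
F7 | step 8 | (4S,5R)-4-{3-[2,4-bis(methoxymethoxy)phenyl]prop-2-yn-1-yl}-2,2,5-trimethyl-5-(4-methylpent-3-en-1-yl)-1,3-dioxolane | CC(C)=CCC[C@@]1(C)OC(C)(C)O[C@H]1CC#Cc1ccc(OCOC)cc1OCOC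
F8 | step 8 | 1-[2,4-bis(methoxymethoxy)phenyl]-3-[(4S,5R)-2,2,5-trimethyl-5-(4-methylpent-3-en-1-yl)-1,3-dioxolan-4-yl]propan-1-one | CC(C)=CCC[C@@]1(C)OC(C)(C)O[C@H]1CCC(=O)c1ccc(OCOC)cc1OCOC
F9 | step 8 | 2-[(tert-butyldimethylsilyl)oxy]-4,6-bis(methoxymethoxy)-5-(3-methylbut-2-en-1-yl)benzaldehyde | O=Cc1c(O[Si](C)(C)C(C)(C)C)cc(OCOC)c(CC=C(C)C)c1OCOC
F10 | step 8 | 1-[2,4-bis(methoxymethoxy)phenyl]-3-{2-[(tert-butyldimethylsilyl)oxy]-4,6-bis(methoxymethoxy)-5-(3-methylbut-2-en-1-yl)phenyl}-3-hydroxy-2-{[(4S,5R)-2,2,5-trimethyl-5-(4-methylpent-3-en-1-yl)-1,3-dioxolan-4-yl]methyl}propan-1-one (diastereomer mixture at C2/C3) | CC(C)=CCC[C@@]1(C)OC(C)(C)O[C@H]1CC(C(O)c1c(O[Si](C)(C)C(C)(C)C)cc(OCOC)c(CC=C(C)C)c1OCOC)C(=O)c1ccc(OCOC)cc1OCOC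
F11 | step 8 | 1-[2,4-bis(methoxymethoxy)phenyl]-3-{2-[(tert-butyldimethylsilyl)oxy]-4,6-bis(methoxymethoxy)-5-(3-methylbut-2-en-1-yl)phenyl}-2-{[(4S,5R)-2,2,5-trimethyl-5-(4-methylpent-3-en-1-yl)-1,3-dioxolan-4-yl]methyl}propane-1,3-dione | CC(C)=CCC[C@@]1(C)OC(C)(C)O[C@H]1CC(C(=O)c1c(O[Si](C)(C)C(C)(C)C)cc(OCOC)c(CC=C(C)C)c1OCOC)C(=O)c1ccc(OCOC)cc1OCOC
F12 | step 8 | 2-[2,4-bis(methoxymethoxy)phenyl]-5,7-bis(methoxymethoxy)-6-(3-methylbut-2-en-1-yl)-3-{[(4S,5R)-2,2,5-trimethyl-5-(4-methylpent-3-en-1-yl)-1,3-dioxolan-4-yl]methyl}-4H-chromen-4-one | CC(C)=CCC[C@@]1(C)OC(C)(C)O[C@H]1Cc1c(-c2ccc(OCOC)cc2OCOC)oc2cc(OCOC)c(CC=C(C)C)c(OCOC)c2c1=O
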